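**Fast, then slow.** Target in the theta flask averages 31.3% around 3.83 min and less, 29.8%, around 9.00 min. Read as a first-order loss, these scattered readings give a sag of 0.00918 min⁻¹. The climb before it, 0.268 min⁻¹ as a fraction of the charge, is far faster than the sag of 0.00287 min⁻¹.

in all of them: starting material 0.20 M
- theta: protic impurity 0.20 M; the very flask that is asked about, followed so far
- eta: protic impurity 0.13 M; run made earlier
- flask: protic impurity 0.200 M; time 15 min

| run | time / min | target / % |
|---|---|---|
| theta | 0.500 | 23.1 |
| theta | 1.33 | 35.6 |
| theta | 2.50 | 32.3 |
| theta | 4.00 | 30.1 |
| theta | 5.00 | 31.5 |
| theta | 8.00 | 30.4 |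
| theta | 10.0 | 29.3 |
| eta | 0.417 | 21.3 |
| eta | 1.33 | 32.9 |
| eta | 2.50 | 36.0 |
| eta | 3.00 | 34.3 |
| eta | 5.00 | 31.7 |
| eta | 6.00 | 32.1 |
| eta | 8.00 | 29.9 |

(each reading ± 1 percentage point)

- Sunday's: at 15 min add starting material, 50.0% of the amount charged, then wait 30 min
- Saturday's: at 15 min take out 90% of the target then present, then wait 30 min
- Monday's: change nothing and wait 30 min more

- what is taken out of target is counted as made
- what was read earlier has a scatter of 1 percentage point, one standard deviation
- additions bring no volume worth counting

- target, in percent of the starting material first charged, at 15 min
- which option adds most target ("none" when 2 percentage points or less is all one gets) (Sunday's / Saturday's / Monday's / none)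
- target present, with what was taken out counted in, in percent of the starting material first charged, after Sunday's
- target present, with what was taken out counted in, in percent of the starting material first charged, after Saturday's

**Balance share.** My reckoning commits to one reading of this shape. When a forward rate and a back rate come level, time drops out of their ratio and a share remains, so target is a fixed share of whatever stands in balance. That is thermodynamic control. Running the sag back to the start, when the whole charge stood in the pool, gives the balance share 32.4%, about a third. The eta flask, with less impurity, reads 31.7% at 5.00 min, beside 31.5% for theta.

**My reckoning.** Carrying the sag forward gives 28.3% at 15 min, so the pool is 87.1%. Over 30 min the sag keeps a factor 0.759. Saturday's banks 25.4% and the rest rebalances, giving 40.6% in all. Sunday's enlarges the pool, giving 33.8%. Monday's falls to 21.4%. I choose Saturday's.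

**The forecast.** It gives 28% now, chooses Saturday's, and puts Sunday's at 28% and Saturday's at 33%, under mine on both. On the cause of the stall it says “The data cannot separate these”.

**The flask.** The asked flask holds 27.9% at 15 min. Saturday's is best, adding 13 percentage points, against 8.9 points for Sunday's and −4.8 points for Monday's. Sunday's ends at 36.8% and Saturday's at 41.1%.

    starting material ⇌ target (K = 2.90, k = 0.0120 s⁻¹)
    target ⇌ isomer of the product (K = 1.60, k = 0.0130 s⁻¹)
    starting material + protic impurity → quenched substrate (k = 0.00640 M⁻¹ s⁻¹)

**Neighbouring flask.** Quenched substrate is what leaves the pool, and the asked flask holds 17.8% of it at 15 min. The share 32.4% of the remainder is 26.6% target, against 27.9% found. The neighbouring flask, charged with 0.050 M of protic impurity, holds 4.92% of quenched substrate at 15 min. The same share of its remainder gives 30.8% target, and that neighbouring flask holds 32.3%.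

(The data are calculated for substances that don't exist.)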